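**Retrosynthetic overview**

1. Target 22 ← tertiary propargylic alcohol 20 (Meyer–Schuster) ← methyl ketone 19 ← 4-hydroxy-2-pyranone amide 16. The pyranone is the last ring formed, from aldehyde 11 and keto ester 12 by dianion aldol, oxidation and lactonisation.
2. Aldehyde amide 11 ← cis-fused lactone acetal 9 by amide opening. The acetal carbon becomes the aldehyde and then pyranone C6; the lactone carbonyl becomes the side-chain carbon C(Me)=.
3. The strategy rests on the cyclohexa-2,4-diene ring (C1 = quaternary carbon bearing methyl and the pyranone, C6 = CH bearing the enone chain). Its diene C2H=C3(Me)–C4H=C5(Me) is C3–C6 of 4,6-dimethyl-2-pyranone 7, and the adjacent cis sp3 carbons C1 and C6 are C4 and C3 of the ring alkene of butenolide 6. Hence 9 ← 6 + 7 by [4+2] addition, then loss of CO2.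
4. Butenolide 6 ← glyoxylic acid + propanal + (+)-menthol.
5. Ring order: butenolide (step 1, sacrificial), carbocycle (step 3), pyranone (step 7).

Key step: step 3

Assumption: of the two acetal epimers formed in step 2, the (5S) epimer is taken to be the one that crystallises, by analogy with the mirror-image menthyloxy furanone series; if the (5R) epimer crystallises instead, the epimers are separated by chromatography and the unwanted one is re-equilibrated with acid.

**Route**

Step 1
Reactants: 1 glyoxylic acid (50% aqueous solution); 2 propanal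
Product: 3 5-hydroxy-4-methylfuran-2(5H)-one (racemic lactol)
Conditions: morpholine·HCl, 1,4-dioxane/H2O, reflux
Reagents that add atoms: none
Why: Amine-mediated Mannich-type aldol condensation of propanal (through its enamine) with glyoxylic acid, dehydration and ring closure of the (Z)-formyl acrylic acid to the pseudo-acid lactol is the standard preparation of this hydroxybutenolide; its only stereocentre is an epimerisable lactol carbon.

Step 2
Reactants: 3 5-hydroxy-4-methylfuran-2(5H)-one; 4 (+)-menthol
Product: 6 (5S)-4-methyl-5-[(1S,2R,5S)-menthyloxy]furan-2(5H)-one, via (5R)-acetal epimer 5 (not isolated)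
Conditions: CSA (cat.), toluene, reflux, Dean–Stark; crystallisation from hexane; mother liquor re-equilibrated with CSA and recrystallised
Reagents that add atoms: none
Why: Acid-catalysed acetalisation of the lactol through the furanone oxocarbenium ion gives both acetal epimers, which interconvert under the acid, so crystallisation of the (5S) epimer sets the C5 configuration that later directs the cycloaddition.

Step 3
Reactants: 6 (5S)-4-methyl-5-[(1S,2R,5S)-menthyloxy]furan-2(5H)-one; 7 4,6-dimethyl-2H-pyran-2-one
Product: 9 (3S,3aS,7aR)-3-[(1S,2R,5S)-menthyloxy]-3a,5,7-trimethyl-3a,7a-dihydro-2-benzofuran-1(3H)-one, via bridged bicyclic lactone 8 (not isolated)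
Conditions: 7 (3 equiv), CH2Cl2, 15 kbar, 50 °C; then toluene, 110 °C (–CO2)
Reagents that add atoms: none
Why: Under pressure the pyranone serves as the diene in a concerted suprafacial [4+2] addition across C3=C4 of the butenolide, its nucleophilic terminus C3 (which carries the large HOMO coefficient through conjugation with the ring oxygen) bonding to the electrophilic, methyl-bearing C4 of 6 and its C6 bonding to C3 of 6; heating at ambient pressure then causes retro-[4+2] loss of CO2 from 8, which returns both bridgeheads to sp2 and leaves the diene at C4=C5–C6=C7 of 9. The closest known chemistry is the Diels–Alder reaction of 2-pyranones with electron-poor alkenes followed by thermal CO2 extrusion, together with the anti-selective cycloadditions of 5-menthyloxyfuran-2(5H)-ones. The carbocycle is closed by an intermolecular cycloaddition that forms C3a–C4 and C7–C7a in one event, and the extrusion closes no ring. C3a and C7a are cis because both are carbons of the ring alkene of 6, and their absolute configuration follows from approach of the diene to the face opposite the C5 menthyloxy group, which sits next to the quaternary centre being formed. The step needs regiocontrol and facial control only: the reverse regiochemistry would join the two methyl-bearing carbons (pyranone C6 and butenolide C4) and is disfavoured both electronically and sterically, while endo/exo selectivity is irrelevant because the bridgehead centres vanish with CO2.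

Step 4
Reactants: 9 (3S,3aS,7aR)-3-[(1S,2R,5S)-menthyloxy]-3a,5,7-trimethyl-3a,7a-dihydro-2-benzofuran-1(3H)-one
Product: 11 (1R,6S)-6-formyl-N-methoxy-N,2,4,6-tetramethylcyclohexa-2,4-diene-1-carboxamide, via ring-opened menthyl hemiacetal 10 (not isolated)
Conditions: MeNHOMe·HCl (slight excess over AlMe3), AlMe3, CH2Cl2, 0 °C → rt; aq. KNaC4H4O6 (Rochelle salt), 0 °C
Reagents that add atoms: N,O-dimethylhydroxylamine hydrochloride, CNOC.Cl
Why: Weinreb aminolysis with the aluminium amide attacks the only carbonyl group, and hemiacetal 10 loses menthol on work-up to unveil the aldehyde on the quaternary carbon, so the two former carbonyl carbons of the dienophile emerge differentiated with neither ring stereocentre touched; 11 is kept cold and used at once because a formyl group on the sp3 carbon of a cyclohexa-1,3-diene can undergo [1,5] shift on heating.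

Step 5
Reactants: 11 (1R,6S)-6-formyl-N-methoxy-N,2,4,6-tetramethylcyclohexa-2,4-diene-1-carboxamide; 12 methyl 2-methyl-3-oxopentanoate
Product: 14 methyl 5-hydroxy-5-[(1S,6R)-6-(methoxy(methyl)carbamoyl)-1,3,5-trimethylcyclohexa-2,4-dien-1-yl]-2,4-dimethyl-3-oxopentanoate (ring configuration as in 11; mixture at the three chain stereocentres), via dilithium dienolate 13 (not isolated)
Conditions: 12 (3 equiv), LiN(i-Pr)2 (6 equiv), THF, 0 °C; then 11, –78 °C; AcOH, –78 °C
Reagents that add atoms: none
Why: Aldol addition of the γ-carbon of the β-keto ester dianion to the non-enolisable aldehyde is fast at –78 °C, where the hindered Weinreb amide is inert, and protonation at –78 °C keeps the new alkoxide from lactonising onto the cis amide; the three new stereocentres are left uncontrolled because all become sp2 carbons in steps 6 and 7.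

Step 6
Reactants: 14 aldol adduct
Product: 15 methyl 5-[(1S,6R)-6-(methoxy(methyl)carbamoyl)-1,3,5-trimethylcyclohexa-2,4-dien-1-yl]-2,4-dimethyl-3,5-dioxopentanoate (ring configuration as in 11; keto/enol and diastereomer mixture)
Conditions: Dess–Martin periodinane, pyridine, CH2Cl2, 0 °C → rt
Reagents that add atoms: none
Why: Dess–Martin oxidation of the secondary alcohol under buffered, non-basic conditions should give the β,δ-diketo ester without retro-aldol cleavage, lactonisation or epimerisation of the ring stereocentres.

Step 7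
Reactants: 15 β,δ-diketo ester
Product: 16 (1R,6S)-6-(4-hydroxy-3,5-dimethyl-2-oxo-2H-pyran-6-yl)-N-methoxy-N,2,4,6-tetramethylcyclohexa-2,4-diene-1-carboxamide
Conditions: DBU (2 equiv), toluene, rt → 50 °C
Reagents that add atoms: none
Why: DBU enolises the δ-ketone towards its only α-carbon and the enol oxygen acylates on the methyl ester with loss of methanol, the standard lactonisation of 3,5-dioxo esters to 4-hydroxy-2-pyranones; DBU is too weak a base to deprotonate the amide α-centre.

Step 8
Reactants: 16 hydroxypyranone Weinreb amide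
Product: 18 6-[(1S,6R)-6-acetyl-1,3,5-trimethylcyclohexa-2,4-dien-1-yl]-4-hydroxy-3,5-dimethyl-2H-pyran-2-one, via magnesium hemiaminal adduct 17 (not isolated)
Conditions: MeMgBr (4 equiv), THF, 0 °C → rt; then 1 M HCl, 0 °C
Reagents that add atoms: methylmagnesium bromide, C[Mg]Br
Why: Weinreb ketone synthesis in which the first equivalent of MeMgBr deprotonates the acidic 4-hydroxy group, the resulting magnesium pyranonate is inert to further attack, and the next equivalent adds to the amide to give chelated adduct 17, which collapses to the methyl ketone only on acidic work-up, so neither over-addition nor epimerisation of the α-centre is expected.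

Step 9
Reactants: 18 hydroxypyranone methyl ketone
Product: 19 2-[(1S,6R)-6-acetyl-1,3,5-trimethylcyclohexa-2,4-dien-1-yl]-6-methoxy-3,5-dimethyl-4H-pyran-4-one
Conditions: MeOSO2F (1.5 equiv), CH2Cl2, 0 °C → rt; aq. NaHCO3
Reagents that add atoms: methyl fluorosulfonate, COS(=O)(=O)F
Why: The hard electrophile methylates the neutral 4-hydroxy-2-pyranone at its more basic C2 carbonyl oxygen and loss of the 4-OH proton then gives the 2-methoxy-4-pyranone, the known regioselective entry to α-methoxy-γ-pyranones, while the ketone is not nucleophilic towards the reagent.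

Step 10
Reactants: 19 methoxypyranone methyl ketone
Product: 20 2-[(1S,6R)-6-(2-hydroxypent-3-yn-2-yl)-1,3,5-trimethylcyclohexa-2,4-dien-1-yl]-6-methoxy-3,5-dimethyl-4H-pyran-4-one (carbinol epimers)
Conditions: MeC≡CMgBr, CeCl3, THF, –78 → 0 °C; aq. NH4Cl
Reagents that add atoms: prop-1-yn-1-ylmagnesium bromide, CC#C[Mg]Br
Why: The propynylcerium reagent is small, strongly oxophilic and hardly basic, so it should add 1,2 to the hindered enolisable ketone without deprotonating the adjacent stereocentre or attacking the vinylogous carbonate carbonyl of the pyranone; the configuration of the new carbinol centre is irrelevant because it is lost in step 11.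

Step 11
Reactants: 20 tertiary propargylic alcohol
Product: 22 2-methoxy-3,5-dimethyl-6-{(1S,6S)-1,3,5-trimethyl-6-[(2E)-4-oxopent-2-en-2-yl]cyclohexa-2,4-dien-1-yl}-4H-pyran-4-one (CNP0353320.2), via allenol 21 (not isolated)
Conditions: ReOCl3(OPPh3)(SMe2) (cat.), 1,2-dimethoxyethane, 60–80 °C
Reagents that add atoms: none
Why: Oxorhenium-catalysed Meyer–Schuster rearrangement transposes the tertiary propargylic hydroxyl 1,3 through the rhenium ester to allenol 21, which tautomerises to the β-methyl enone; the (E) isomer, with the bulky ring carbon trans to the acetyl group, is thermodynamically preferred, and the neutral, non-π-acidic catalyst avoids both enyne cycloisomerisation with the ring diene and base that could epimerise the doubly allylic C6–H.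

**Compound list**

1 | glyoxylic acid | OC(=O)C=O | starting material
2 | propanal | CCC=O | starting material
3 | 5-hydroxy-4-methylfuran-2(5H)-one (racemic) | CC1=CC(=O)OC1O | intermediate
4 | (+)-menthol, (1S,2R,5S)-5-methyl-2-(propan-2-yl)cyclohexan-1-ol | CC(C)[C@H]1CC[C@H](C)C[C@@H]1O | starting material
5 | (5R)-4-methyl-5-[(1S,2R,5S)-menthyloxy]furan-2(5H)-one | CC1=CC(=O)O[C@H]1O[C@H]1C[C@@H](C)CC[C@@H]1C(C)C | intermediate (not isolated)
6 | (5S)-4-methyl-5-[(1S,2R,5S)-menthyloxy]furan-2(5H)-one | CC1=CC(=O)O[C@@H]1O[C@H]1C[C@@H](C)CC[C@@H]1C(C)C | intermediate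
7 | 4,6-dimethyl-2H-pyran-2-one | CC1=CC(=O)OC(C)=C1 | starting material
8 | bridged Diels–Alder adduct: 1,8-dimethyl-2-oxabicyclo[2.2.2]oct-7-en-3-one whose C5–C6 bond is the cis ring-fusion bond of the menthyloxy γ-lactone (C5 = quaternary methyl carbon bonded to the acetal carbon, C6 bonded to the lactone carbonyl); endo/exo mixture | C[C@]12C3C(C)=CC(C)(OC3=O)[C@H]1C(=O)O[C@@H]2O[C@H]1C[C@@H](C)CC[C@@H]1C(C)C | intermediate (not isolated)
9 | (3S,3aS,7aR)-3-[(1S,2R,5S)-menthyloxy]-3a,5,7-trimethyl-3a,7a-dihydro-2-benzofuran-1(3H)-one (cis-fused; 3a-methyl, 7a-H and menthyloxy on the same face of the lactone ring) | C[C@]12C=C(C)C=C(C)[C@H]1C(=O)O[C@@H]2O[C@H]1C[C@@H](C)CC[C@@H]1C(C)C | intermediate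
10 | (1R,6S)-6-[hydroxy(menthyloxy)methyl]-N-methoxy-N,2,4,6-tetramethylcyclohexa-2,4-diene-1-carboxamide (hemiacetal, acetal configuration as in 9) | O[C@@H]([C@@]1(C)C=C(C)C=C(C)[C@H]1C(=O)N(C)OC)O[C@H]1C[C@@H](C)CC[C@@H]1C(C)C | intermediate (not isolated)
11 | (1R,6S)-6-formyl-N-methoxy-N,2,4,6-tetramethylcyclohexa-2,4-diene-1-carboxamide (formyl and carboxamide cis) | O=C[C@@]1(C)C=C(C)C=C(C)[C@H]1C(=O)N(C)OC | intermediate
12 | methyl 2-methyl-3-oxopentanoate | CCC(=O)C(C)C(=O)OC | starting material
13 | dilithium dienolate of 12 | CC=C([O-])C(C)=C([O-])OC.[Li+].[Li+] | intermediate (not isolated)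
14 | methyl 5-hydroxy-5-[(1S,6R)-6-(methoxy(methyl)carbamoyl)-1,3,5-trimethylcyclohexa-2,4-dien-1-yl]-2,4-dimethyl-3-oxopentanoate (ring as in 11; chain diastereomers) | COC(=O)C(C)C(=O)C(C)C(O)[C@@]1(C)C=C(C)C=C(C)[C@H]1C(=O)N(C)OC | intermediate
15 | methyl 5-[(1S,6R)-6-(methoxy(methyl)carbamoyl)-1,3,5-trimethylcyclohexa-2,4-dien-1-yl]-2,4-dimethyl-3,5-dioxopentanoate (ring as in 11) | COC(=O)C(C)C(=O)C(C)C(=O)[C@@]1(C)C=C(C)C=C(C)[C@H]1C(=O)N(C)OC | intermediate
16 | (1R,6S)-6-(4-hydroxy-3,5-dimethyl-2-oxo-2H-pyran-6-yl)-N-methoxy-N,2,4,6-tetramethylcyclohexa-2,4-diene-1-carboxamide | O=C1OC([C@@]2(C)C=C(C)C=C(C)[C@H]2C(=O)N(C)OC)=C(C)C(O)=C1C | intermediate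
17 | tetrahedral adduct of 16 with MeMgBr (N-methoxy-N-methyl hemiaminal, present as its magnesium salt; neutral form drawn) | O=C1OC([C@@]2(C)C=C(C)C=C(C)[C@H]2C(C)(O)N(C)OC)=C(C)C(O)=C1C | intermediate (not isolated)
18 | 6-[(1S,6R)-6-acetyl-1,3,5-trimethylcyclohexa-2,4-dien-1-yl]-4-hydroxy-3,5-dimethyl-2H-pyran-2-one | O=C1OC([C@@]2(C)C=C(C)C=C(C)[C@H]2C(C)=O)=C(C)C(O)=C1C | intermediate
19 | 2-[(1S,6R)-6-acetyl-1,3,5-trimethylcyclohexa-2,4-dien-1-yl]-6-methoxy-3,5-dimethyl-4H-pyran-4-one | COc1oc([C@@]2(C)C=C(C)C=C(C)[C@H]2C(C)=O)c(C)c(=O)c1C | intermediate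
20 | 2-[(1S,6R)-6-(2-hydroxypent-3-yn-2-yl)-1,3,5-trimethylcyclohexa-2,4-dien-1-yl]-6-methoxy-3,5-dimethyl-4H-pyran-4-one (carbinol epimers) | COc1oc([C@@]2(C)C=C(C)C=C(C)[C@H]2C(C)(O)C#CC)c(C)c(=O)c1C | intermediate
21 | allenol: 2-[(1S,6S)-6-(4-hydroxypenta-2,3-dien-2-yl)-1,3,5-trimethylcyclohexa-2,4-dien-1-yl]-6-methoxy-3,5-dimethyl-4H-pyran-4-one | COc1oc([C@@]2(C)C=C(C)C=C(C)[C@H]2C(C)=C=C(C)O)c(C)c(=O)c1C | intermediate (not isolated)
22 | 2-methoxy-3,5-dimethyl-6-{(1S,6S)-1,3,5-trimethyl-6-[(2E)-4-oxopent-2-en-2-yl]cyclohexa-2,4-dien-1-yl}-4H-pyran-4-one | COc1oc([C@@]2(C)C=C(C)C=C(C)[C@H]2/C(C)=C/C(C)=O)c(C)c(=O)c1C | target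

**Step count**

Total steps: 11. Longest linear sequence: 11 steps (glyoxylic acid and propanal to 22; compounds 4, 7 and 12 are purchased).

**Steps most likely to fail, with fallbacks**

Step 3. The cycloaddition may be too slow, because a trisubstituted, singly activated alkene meets an unactivated, aromatically stabilised diene; alternatively the bridged adduct may revert to 6 and 7 on heating instead of losing CO2. The fallback separates activation from chirality and sets out from pyranone 7. Heating 7 (in excess, to limit a second addition) with commercial citraconic anhydride (CC1=CC(=O)OC1=O) in xylene at 140 °C should give the bridged anhydride adduct F1, which loses CO2 under these conditions to give racemic cis-3a,5,7-trimethyl-3a,7a-dihydro-2-benzofuran-1,3-dione F2; the regiochemical argument is the same, the methyl-bearing alkene carbon bonding to pyranone C3. LiAlH(O-t-Bu)3 in THF at –30 °C reduces the carbonyl group next to the quaternary carbon, the usual site of hydride attack on 2,2-disubstituted succinic anhydrides, to the racemic hydroxy lactone 3-hydroxy-3a,5,7-trimethyl-3a,7a-dihydro-2-benzofuran-1(3H)-one F3. Acetalisation of this with (+)-menthol 4 (CSA, toluene, Dean–Stark) gives diastereomeric menthyl acetals, from which 9 is separated by crystallisation or chromatography; the route is rejoined at 9.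

Step 5. Addition to the neopentyl aldehyde may be slow, the aldolate (or alcohol 14 on standing) may close onto the cis amide to a γ-lactone that can no longer be oxidised to the diketone, or the adduct may revert by retro-aldol cleavage. The fallback makes the C–C bond by acylation, so that no alcohol is ever present, and sets out from 11. Oxidation of 11 (NaClO2, NaH2PO4, 2-methyl-2-butene, t-BuOH/H2O, 0 °C) gives (1S,6R)-6-(methoxy(methyl)carbamoyl)-1,3,5-trimethylcyclohexa-2,4-diene-1-carboxylic acid F4. Activation with 1,1'-carbonyldiimidazole in THF gives the acyl imidazole F5, and C-acylation of dianion 13 at its γ-carbon (THF, –78 → 0 °C) gives diketo ester 15 directly; the route is rejoined at 15.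

Step 11. The tertiary propargylic alcohol may ionise and dehydrate to enynes, or the transposition may stop at an E/Z mixture that does not equilibrate. The fallback sets out from ketone 19. Peterson olefination with the lithium enolate of ethyl (trimethylsilyl)acetate (LiN(i-Pr)2, THF, –78 °C → rt) should give, after separation from the Z isomer, ethyl (2E)-3-[(1S,6S)-6-(6-methoxy-3,5-dimethyl-4-oxo-4H-pyran-2-yl)-2,4,6-trimethylcyclohexa-2,4-dien-1-yl]but-2-enoate F6. MeNHOMe·HCl with i-PrMgCl (THF, –20 °C) converts this into the corresponding N-methoxy-N-methyl but-2-enamide F7, and MeMgBr (THF, –78 → 0 °C) gives 22; the route is rejoined at the target 22.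

**Further compounds**

F1 | step 3 | bridged anhydride adduct of 7 and citraconic anhydride (racemic, one enantiomer drawn; endo/exo mixture) | C[C@]12C3C(C)=CC(C)(OC3=O)[C@H]1C(=O)OC2=O
F2 | step 3 | cis-3a,5,7-trimethyl-3a,7a-dihydro-2-benzofuran-1,3-dione (racemic, one enantiomer drawn) | C[C@]12C=C(C)C=C(C)[C@H]1C(=O)OC2=O
F3 | step 3 | cis-3-hydroxy-3a,5,7-trimethyl-3a,7a-dihydro-2-benzofuran-1(3H)-one (racemic, one enantiomer drawn; lactol epimers) | C[C@]12C=C(C)C=C(C)[C@H]1C(=O)OC2O
F4 | step 5 | (1S,6R)-6-(methoxy(methyl)carbamoyl)-1,3,5-trimethylcyclohexa-2,4-diene-1-carboxylic acid | OC(=O)[C@@]1(C)C=C(C)C=C(C)[C@H]1C(=O)N(C)OC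
F5 | step 5 | (1R,6S)-6-(1H-imidazole-1-carbonyl)-N-methoxy-N,2,4,6-tetramethylcyclohexa-2,4-diene-1-carboxamide | O=C(n1ccnc1)[C@@]1(C)C=C(C)C=C(C)[C@H]1C(=O)N(C)OC
F6 | step 11 | ethyl (2E)-3-[(1S,6S)-6-(6-methoxy-3,5-dimethyl-4-oxo-4H-pyran-2-yl)-2,4,6-trimethylcyclohexa-2,4-dien-1-yl]but-2-enoate | COc1oc([C@@]2(C)C=C(C)C=C(C)[C@H]2/C(C)=C/C(=O)OCC)c(C)c(=O)c1C
F7 | step 11 | (2E)-N-methoxy-3-[(1S,6S)-6-(6-methoxy-3,5-dimethyl-4-oxo-4H-pyran-2-yl)-2,4,6-trimethylcyclohexa-2,4-dien-1-yl]-N-methylbut-2-enamide | COc1oc([C@@]2(C)C=C(C)C=C(C)[C@H]2/C(C)=C/C(=O)N(C)OC)c(C)c(=O)c1C
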